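**Retrosynthetic overview**
- The terminal alkyne is made last by one-carbon homologation of an aldehyde, which comes from a primary alcohol.
- The (E)-enyne is cut at its C(sp)–C(sp2) bond into a 1,2-dioxane core with a pent-4-ynyl chain and (9E)-10-iododec-9-en-1-ol; the iodide has no alkyne, so no protecting group is needed.
- The only ring, the 1,2-dioxane, is opened at O2–C3 and at the C6 ketal to an achiral keto-enoate, H2O2 and MeOH. In one flask the C6 ketone forms a perhydrate, an enantioselective 6-exo peroxy-Michael addition sets C3, and acid methanolysis sets C6.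
- The keto-enoate comes from hex-5-ynoic acid, Meldrum's acid and methyl 4-bromocrotonate by β-keto ester alkylation and decarboxylation.
- Ring order: the single dioxane ring is closed in step 4, before the side chain is extended.

**Assumptions**
- The SMILES corresponds to (3S,6R): OMe and CH2CO2Me are cis, with OMe axial and both carbon substituents equatorial.
- The sense of induction of the squaramide in step 4 cannot be predicted with certainty. The quinine-derived catalyst is taken to deliver the peroxide to the Si face of C3 (3S); if the first run shows the opposite, the commercial quinidine-derived pseudo-enantiomer is used with no other change.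
- Hex-5-ynoic acid, dec-9-yn-1-ol, Schwartz reagent and the Bestmann–Ohira reagent are taken as catalogue chemicals.

**Route**

Step 1
Reactants: 1 hex-5-ynoic acid; 2 Meldrum's acid (2,2-dimethyl-1,3-dioxane-4,6-dione); 3 tert-butanol
Product: 5 tert-butyl 3-oxooct-7-ynoate, via acyl Meldrum's acid 4 (not isolated)
Conditions: DCC (1.1 equiv), DMAP (1.2 equiv), CH2Cl2, 0 °C → rt; filter, acid wash; then t-BuOH (5 equiv), PhMe, 90 °C
Reagents that add atoms: Meldrum's acid, CC1(C)OC(=O)CC(=O)O1; tert-butanol, CC(C)(C)O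
Why: Carbodiimide C-acylation of Meldrum's acid followed by thermal alcoholysis (loss of acetone and CO2) is the standard Meldrum's acid β-keto ester synthesis and leaves the terminal alkyne untouched; no stereocentre is formed.

Step 2
Reactants: 5 tert-butyl 3-oxooct-7-ynoate; 6 methyl (2E)-4-bromobut-2-enoate
Product: 7 1-tert-butyl 6-methyl (4E)-2-(hex-5-ynoyl)hex-4-enedioate (racemic)
Conditions: K2CO3 (1.5 equiv), acetone, rt (5 in slight excess)
Reagents that add atoms: methyl (2E)-4-bromobut-2-enoate, COC(=O)/C=C/CBr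
Why: SN2 C-alkylation of the soft β-keto ester enolate by the allylic bromide installs the complete enoate arm with its E geometry; the new stereocentre is racemic and is removed in step 3.

Step 3
Reactants: 7 1-tert-butyl 6-methyl (4E)-2-(hex-5-ynoyl)hex-4-enedioate
Product: 9 methyl (2E)-6-oxoundec-2-en-10-ynoate, via β-keto acid 8 (not isolated)
Conditions: TFA/CH2Cl2 (1:4), rt; concentrate; PhMe, 80 °C
Reagents that add atoms: none
Why: Acidolysis of the tert-butyl ester (isobutene loss) and decarboxylation of the β-keto acid complete an acetoacetic-ester ketone synthesis; the methyl enoate, ketone and alkyne are inert to TFA.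

Step 4
Reactants: 9 methyl (2E)-6-oxoundec-2-en-10-ynoate; 10 hydrogen peroxide; 11 methanol
Product: 14 methyl 2-[(3S,6R)-6-methoxy-6-(pent-4-yn-1-yl)-1,2-dioxan-3-yl]acetate, via hydroperoxy hemiketal 12 (not isolated), via cyclic peroxyhemiketal 13 (not isolated)
Conditions: anhydrous H2O2 (ca. 2 M in Et2O, 1.5 equiv), quinine-derived bifunctional squaramide [N-3,5-bis(trifluoromethyl)phenyl-N′-(9-deoxy-epi-quinin-9-yl)squaramide, 10 mol %], PhMe, 0 °C; water wash to remove H2O2; then MeOH, CSA (10 mol %), 3 Å MS, 0 °C → rt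
Reagents that add atoms: hydrogen peroxide, OO; methanol, CO
Why: Proposed new method: H2O2 adds reversibly to the C6 ketone to give perhydrate 12, whose OOH group (more acidic than the geminal OH and an α-effect nucleophile) is engaged by the quinuclidine while the squaramide NH pair hydrogen-bonds the ester carbonyl, so that a 6-exo-trig peroxy-Michael addition to the Si face of C3 sets the 3S centre and the quinuclidinium protonates the enolate before it can attack the O–O bond; acid methanolysis of 13 through the peroxycarbenium ion then sets C6 under thermodynamic (anomeric) control with OMe axial and both carbon chains equatorial, which is the cis (6R) isomer; the closest known reactions are the amine/fluoroalcohol-mediated intramolecular conjugate addition of α-alkoxy hydroperoxides to enoates, the amine-catalysed asymmetric hydroperoxidation of enones that ends in cyclic peroxyhemiketals, squaramide-catalysed oxa-Michael additions, and the acid-catalysed etherification of cyclic peroxyhemiketals to peroxyketals.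

Step 5
Reactants: 15 dec-9-yn-1-ol; 16 iodine
Product: 18 (9E)-10-iododec-9-en-1-ol, via alkenylzirconocene 17 (not isolated)
Conditions: Cp2Zr(H)Cl (2.2 equiv), THF, rt; then I2 (1.1 equiv), 0 °C; aqueous work-up
Reagents that add atoms: iodine, II
Why: Hydrozirconation–iodination: the first equivalent of Schwartz reagent is consumed by the OH, syn addition places Zr on the terminal carbon, and iodinolysis with retention gives only the (E)-iodide.

Step 6
Reactants: 14 methyl 2-[(3S,6R)-6-methoxy-6-(pent-4-yn-1-yl)-1,2-dioxan-3-yl]acetate; 18 (9E)-10-iododec-9-en-1-ol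
Product: 19 methyl 2-[(3S,6R)-6-[(6E)-15-hydroxypentadec-6-en-4-yn-1-yl]-6-methoxy-1,2-dioxan-3-yl]acetate
Conditions: PdCl2(PPh3)2 (3 mol %), CuI (6 mol %), i-Pr2NH (3 equiv), THF (degassed), rt
Reagents that add atoms: none
Why: Sonogashira coupling proceeds with retention of the E geometry, dialkyl peroxides and peroxyketals tolerate Pd(0)/Cu(I)/amine at room temperature, and 18 has no alkyne that could self-couple; both stereocentres are untouched.

Step 7
Reactants: 19 methyl 2-[(3S,6R)-6-[(6E)-15-hydroxypentadec-6-en-4-yn-1-yl]-6-methoxy-1,2-dioxan-3-yl]acetate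
Product: 20 methyl 2-[(3S,6R)-6-methoxy-6-[(6E)-15-oxopentadec-6-en-4-yn-1-yl]-1,2-dioxan-3-yl]acetate
Conditions: Dess–Martin periodinane (1.3 equiv), pyridine (3 equiv), CH2Cl2, 0 °C → rt
Reagents that add atoms: none
Why: Dess–Martin oxidation under pyridine buffering is neutral and does not touch the peroxide, the acid-labile peroxyketal or the enyne.

Step 8
Reactants: 20 methyl 2-[(3S,6R)-6-methoxy-6-[(6E)-15-oxopentadec-6-en-4-yn-1-yl]-1,2-dioxan-3-yl]acetate; 21 dimethyl (1-diazo-2-oxopropyl)phosphonate
Product: 22 methyl 2-[(3S,6R)-6-[(6E)-hexadec-6-ene-4,15-diyn-1-yl]-6-methoxy-1,2-dioxan-3-yl]acetate (target)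
Conditions: K2CO3 (2 equiv), MeOH, 0 °C → rt
Reagents that add atoms: dimethyl (1-diazo-2-oxopropyl)phosphonate, COP(=O)(OC)C(=[N+]=[N-])C(C)=O
Why: Ohira–Bestmann (Seyferth–Gilbert) homologation: the diazomethylphosphonate anion formed by methanolysis adds to the aldehyde, cycloelimination and 1,2-H shift of the alkylidene carbene give the terminal alkyne, and K2CO3/MeOH is mild enough for the methyl ester and the peroxyketal.

**Compound list**

1 | hex-5-ynoic acid | C#CCCCC(=O)O | starting material
2 | Meldrum's acid (2,2-dimethyl-1,3-dioxane-4,6-dione) | CC1(C)OC(=O)CC(=O)O1 | starting material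
3 | tert-butanol | CC(C)(C)O | starting material
4 | 5-(1-hydroxyhex-5-yn-1-ylidene)-2,2-dimethyl-1,3-dioxane-4,6-dione (acyl Meldrum's acid) | C#CCCCC(O)=C1C(=O)OC(C)(C)OC1=O | intermediate
5 | tert-butyl 3-oxooct-7-ynoate | C#CCCCC(=O)CC(=O)OC(C)(C)C | intermediate
6 | methyl (2E)-4-bromobut-2-enoate | COC(=O)/C=C/CBr | starting material
7 | 1-tert-butyl 6-methyl (4E)-2-(hex-5-ynoyl)hex-4-enedioate (racemic) | C#CCCCC(=O)C(C/C=C/C(=O)OC)C(=O)OC(C)(C)C | intermediate
8 | (4E)-2-(hex-5-ynoyl)-6-methoxy-6-oxohex-4-enoic acid (β-keto acid) | C#CCCCC(=O)C(C/C=C/C(=O)OC)C(=O)O | intermediate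
9 | methyl (2E)-6-oxoundec-2-en-10-ynoate | C#CCCCC(=O)CC/C=C/C(=O)OC | intermediate
10 | hydrogen peroxide | OO | starting material
11 | methanol | CO | starting material
12 | methyl (2E)-6-hydroperoxy-6-hydroxyundec-2-en-10-ynoate (perhydrate, C6 equilibrating) | C#CCCCC(O)(OO)CC/C=C/C(=O)OC | intermediate
13 | methyl 2-[(3S)-6-hydroxy-6-(pent-4-yn-1-yl)-1,2-dioxan-3-yl]acetate (C6 anomers) | C#CCCCC1(O)CC[C@@H](CC(=O)OC)OO1 | intermediate
14 | methyl 2-[(3S,6R)-6-methoxy-6-(pent-4-yn-1-yl)-1,2-dioxan-3-yl]acetate | C#CCCC[C@]1(OC)CC[C@@H](CC(=O)OC)OO1 | intermediate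
15 | dec-9-yn-1-ol | C#CCCCCCCCCO | starting material
16 | iodine | II | starting material
17 | Cp2Zr(Cl)–O(CH2)8CH=CH–Zr(Cl)Cp2, (E)-alkenylzirconocene of the zirconium alkoxide | Cl[Zr](C1C=CC=C1)(C1C=CC=C1)OCCCCCCCC/C=C/[Zr](Cl)(C1C=CC=C1)C1C=CC=C1 | intermediate
18 | (9E)-10-iododec-9-en-1-ol | OCCCCCCCC/C=C/I | intermediate
19 | methyl 2-[(3S,6R)-6-[(6E)-15-hydroxypentadec-6-en-4-yn-1-yl]-6-methoxy-1,2-dioxan-3-yl]acetate | OCCCCCCCC/C=C/C#CCCC[C@]1(OC)CC[C@@H](CC(=O)OC)OO1 | intermediate
20 | methyl 2-[(3S,6R)-6-methoxy-6-[(6E)-15-oxopentadec-6-en-4-yn-1-yl]-1,2-dioxan-3-yl]acetate | O=CCCCCCCC/C=C/C#CCCC[C@]1(OC)CC[C@@H](CC(=O)OC)OO1 | intermediate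
21 | dimethyl (1-diazo-2-oxopropyl)phosphonate (Bestmann–Ohira reagent) | COP(=O)(OC)C(=[N+]=[N-])C(C)=O | starting material
22 | methyl 2-[(3S,6R)-6-[(6E)-hexadec-6-ene-4,15-diyn-1-yl]-6-methoxy-1,2-dioxan-3-yl]acetate | C#CCCCCCCC/C=C/C#CCCC[C@]1(OC)CC[C@@H](CC(=O)OC)OO1 | target

**Totals**
Total step count: 8. Longest linear sequence: 7 (steps 1, 2, 3, 4, 6, 7, 8); step 5 is a one-step side branch.

**Steps most likely to fail and their fallbacks**

Step 4 is the main risk. The enantioselectivity is unproven. The hemiketal OH of 12 may compete by 5-exo attack to give a tetrahydrofuran. H2O2 may slowly N-oxidise the catalyst. The ester enolate may close to an epoxide. The fallback replaces the catalytic asymmetric cascade by a stepwise ring formation of known type followed by resolution. It sets out from 9. Urea·H2O2 and catalytic Sc(OTf)3 in MeOH convert the ketone into the racemic α-methoxy hydroperoxide methyl (2E)-6-hydroperoxy-6-methoxyundec-2-en-10-ynoate F1, which has only one nucleophilic oxygen. Et2NH in CF3CH2OH then closes the ring by peroxy-Michael addition. This gives 14 together with its enantiomer methyl 2-[(3R,6S)-6-methoxy-6-(pent-4-yn-1-yl)-1,2-dioxan-3-yl]acetate F2 and the racemic C6-epimer methyl 2-[(3S*,6S*)-6-methoxy-6-(pent-4-yn-1-yl)-1,2-dioxan-3-yl]acetate F3. CSA in MeOH equilibrates F3 into the cis pair, and preparative chiral HPLC removes F2. The fallback comes back to the route at 14.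

Step 8 is the second risk. K2CO3/MeOH acts on a β-peroxy ester, and a retro-Michael/re-addition would erode C3 or open the ring. The fallback carries the terminal alkyne through the coupling as a silyl alkyne and avoids the late base. It sets out from 15 and 14. Treating 15 with n-BuLi (2.1 equiv) and TMSCl (2.2 equiv) gives trimethyl{[10-(trimethylsilyl)dec-9-yn-1-yl]oxy}silane F7. Its O–Si bond is cleaved on 1 M HCl work-up to give 10-(trimethylsilyl)dec-9-yn-1-ol F8. Dess–Martin oxidation gives 10-(trimethylsilyl)dec-9-ynal F9. Takai olefination (CrCl2, CHI3, THF/dioxane) gives [(10E)-11-iodoundec-10-en-1-yn-1-yl]trimethylsilane F10. Sonogashira coupling of F10 with 14 under the conditions of step 6 gives methyl 2-[(3S,6R)-6-methoxy-6-[(6E)-16-(trimethylsilyl)hexadec-6-ene-4,15-diyn-1-yl]-1,2-dioxan-3-yl]acetate F11. TBAF buffered with AcOH in THF at 0 °C removes the silyl group. The fallback comes back to the route at 22 and costs one step more.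

Step 6 is the third risk. Pd/Cu/amine may decompose the peroxide, or 14 may undergo Glaser dimerisation. The fallback moves the coupling ahead of peroxide formation. It sets out from 9. Sonogashira coupling of 9 with 18 under the same conditions gives methyl (2E,12E)-21-hydroxy-6-oxohenicosa-2,12-dien-10-ynoate F4. The step-4 cascade is then run on F4. It passes through the perhydrate methyl (2E,12E)-6-hydroperoxy-6,21-dihydroxyhenicosa-2,12-dien-10-ynoate F5 and the cyclic peroxyhemiketal methyl 2-[(3S)-6-hydroxy-6-[(6E)-15-hydroxypentadec-6-en-4-yn-1-yl]-1,2-dioxan-3-yl]acetate F6. The fallback comes back to the route at 19 with the same step count.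

**Further compounds**

F1 | step 4 | methyl (2E)-6-hydroperoxy-6-methoxyundec-2-en-10-ynoate (racemic) | C#CCCCC(OC)(OO)CC/C=C/C(=O)OC
F2 | step 4 | methyl 2-[(3R,6S)-6-methoxy-6-(pent-4-yn-1-yl)-1,2-dioxan-3-yl]acetate | C#CCCC[C@@]1(OC)CC[C@H](CC(=O)OC)OO1
F3 | step 4 | methyl 2-[(3S*,6S*)-6-methoxy-6-(pent-4-yn-1-yl)-1,2-dioxan-3-yl]acetate (racemic C6-epimer, 3S,6S form drawn) | C#CCCC[C@@]1(OC)CC[C@@H](CC(=O)OC)OO1
F4 | step 6 | methyl (2E,12E)-21-hydroxy-6-oxohenicosa-2,12-dien-10-ynoate | OCCCCCCCC/C=C/C#CCCCC(=O)CC/C=C/C(=O)OC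
F5 | step 6 | methyl (2E,12E)-6-hydroperoxy-6,21-dihydroxyhenicosa-2,12-dien-10-ynoate | OCCCCCCCC/C=C/C#CCCCC(O)(OO)CC/C=C/C(=O)OC
F6 | step 6 | methyl 2-[(3S)-6-hydroxy-6-[(6E)-15-hydroxypentadec-6-en-4-yn-1-yl]-1,2-dioxan-3-yl]acetate (C6 anomers) | OCCCCCCCC/C=C/C#CCCCC1(O)CC[C@@H](CC(=O)OC)OO1
F7 | step 8 | trimethyl{[10-(trimethylsilyl)dec-9-yn-1-yl]oxy}silane | C[Si](C)(C)C#CCCCCCCCCO[Si](C)(C)C
F8 | step 8 | 10-(trimethylsilyl)dec-9-yn-1-ol | C[Si](C)(C)C#CCCCCCCCCO
F9 | step 8 | 10-(trimethylsilyl)dec-9-ynal | C[Si](C)(C)C#CCCCCCCCC=O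
F10 | step 8 | [(10E)-11-iodoundec-10-en-1-yn-1-yl]trimethylsilane | C[Si](C)(C)C#CCCCCCCC/C=C/I
F11 | step 8 | methyl 2-[(3S,6R)-6-methoxy-6-[(6E)-16-(trimethylsilyl)hexadec-6-ene-4,15-diyn-1-yl]-1,2-dioxan-3-yl]acetate | C[Si](C)(C)C#CCCCCCCC/C=C/C#CCCC[C@]1(OC)CC[C@@H](CC(=O)OC)OO1
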